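**Retrosynthetic overview**

1. The C8–O bond is made last: the target comes from the α-branched C17 aldehyde (C8–H) by an internal, invertive C–O closure (methoxy-oxirane) that places oxygen on the hindered, C10-methyl face.
2. That aldehyde comes from the spiro-epoxide of the exocyclic 8(17)-alkene (epoxidation, then Meinwald hydride shift).
3. The bicycle comes from a (14R)-epoxy tetraenoic acid in one titanocene radical cascade: ring A closes first, then ring B; C3 controls C5, C10 and C9.
4. The epoxide comes from the tetraenoic acid by asymmetric terminal epoxidation; this C–O bond fixes the absolute configuration.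
5. The (2Z,6E,10E)-C20 acid comes from 3-methylbut-2-enoic acid and (2E,6E)-farnesyl bromide by γ-allylation, which sets the 13Z alkene.

Assumption: (2E,6E)-farnesyl bromide is bought as a catalogue reagent (otherwise one step, PBr3, from (2E,6E)-farnesol); "ent-" names denote mirror images of normal labdane descriptors, and faces are given relative to the C10 methyl.

**Route**

Step 1
Reactants: 1 3-methylbut-2-enoic acid; 2 (2E,6E)-farnesyl bromide
Product: 5 (2Z,6E,10E)-3,7,11,15-tetramethylhexadeca-2,6,10,14-tetraenoic acid, via dilithium dienediolate 3 (not isolated), via lithium copper dienolate 4 (not isolated)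
Conditions: LiN(iPr)2 (2.1 equiv, commercial solution), THF, −78 → 0 °C; CuI (1.1 equiv), −78 °C; 2 (0.85 equiv), −78 → −20 °C; 1 M HCl; AgNO3–silica chromatography
Reagents that add atoms: none
Why: γ-Selective allylation of a copper dienolate (Katzenellenbogen alkylation): syn deprotonation of the carboxylate-facing methyl gives the chelated, U-shaped dienediolate 3, and its monovalent-copper form 4 couples with the allylic bromide at the γ-carbon by SN2, so the new chain ends up cis to the carboxylate (2Z expected to predominate, roughly 4:1; the 2E and α-alkylated acids are removed on AgNO3–silica) while both E alkenes of 2 pass through unchanged.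

Step 2
Reactants: 5 (2Z,6E,10E)-3,7,11,15-tetramethylhexadeca-2,6,10,14-tetraenoic acid
Product: 6 (2Z,6E,10E)-13-[(2R)-3,3-dimethyloxiran-2-yl]-3,7,11-trimethyltrideca-2,6,10-trienoic acid
Conditions: D-fructose-derived Shi ketone (1,2:4,5-di-O-isopropylidene-β-D-erythro-2,3-hexodiulo-2,6-pyranose, 0.3 equiv), KHSO5 (as Oxone, 1.1 equiv), K2CO3, Bu4NHSO4 (cat.), MeCN–(MeO)2CH2 / aq. Na2B4O7–EDTA (pH 10.5), −5 °C, to about 70% conversion; 0.5 M HCl to pH 5 at 0 °C
Reagents that add atoms: potassium peroxymonosulfate KHSO5, [K+].[O-]S(=O)(=O)OO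
Why: Shi asymmetric epoxidation (chiral dioxirane, spiro transition state): the D-fructose-derived ketone delivers oxygen to the face of the terminal trisubstituted alkene that gives the 14R epoxide (≥90% ee expected); the conjugated C2 alkene is electronically deactivated and the internal alkenes are more hindered, so the terminal mono-epoxide is the main product at partial conversion (recovered 5 is recycled).

Step 3
Reactants: 6 (2Z,6E,10E)-13-[(2R)-3,3-dimethyloxiran-2-yl]-3,7,11-trimethyltrideca-2,6,10-trienoic acid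
Product: 9 ent-3β-hydroxylabda-8(17),13Z-dien-15-oic acid, via trimethylsilyl ester 7 (not isolated), via bis-silyl bicycle 8 (not isolated)
Conditions: Me3SiCl (4 equiv), 2,4,6-collidine (7 equiv), THF, rt, 15 min; Cp2TiCl2 (0.2 equiv), Mn dust (8 equiv), THF (0.02 M), rt, 16 h; then 1 M HCl, THF, rt
Reagents that add atoms: none
Why: Titanocene-catalysed radical epoxypolyene cyclization (Nugent–RajanBabu epoxide opening by Cp2TiCl, then 6-endo/6-endo closure through a chair–chair array, ring A before ring B, ended by trapping of the C8 radical with trivalent titanium and β-hydride elimination to the exocyclic alkene): the epoxide-derived C3 centre sits with its oxygen equatorial and thereby sets C5, C10 and C9 (trans-decalin, side chain equatorial), the in situ silyl ester keeps the carboxyl group off titanium, and the conjugated enoate is a polarity-mismatched, hindered acceptor, so the cascade stops at the bicycle.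

Step 4
Reactants: 9 ent-3β-hydroxylabda-8(17),13Z-dien-15-oic acid
Product: 10 ent-8α,17-epoxy-3β-hydroxylabd-13Z-en-15-oic acid
Conditions: mCPBA (1.05 equiv), CH2Cl2, −20 → 0 °C
Reagents that add atoms: 3-chloroperoxybenzoic acid (mCPBA), OOC(=O)c1cccc(Cl)c1
Why: Prilezhaev epoxidation: the electron-rich 1,1-disubstituted alkene reacts far faster than the conjugated trisubstituted one, and the peracid approaches anti to the axial C10 methyl; the minor epimer need not be removed because both converge in step 5 and C8 becomes sp2 again in step 6.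

Step 5
Reactants: 10 ent-8α,17-epoxy-3β-hydroxylabd-13Z-en-15-oic acid
Product: 11 ent-3β-hydroxy-17-oxolabd-13Z-en-15-oic acid (C8–H cis to the C10 methyl)
Conditions: BF3·OEt2 (0.2 equiv), CH2Cl2, −78 → −30 °C
Reagents that add atoms: none
Why: Meinwald rearrangement: BF3 ionises the tertiary C8–O bond and a 1,2-hydride shift from C17 gives the aldehyde, both epoxide epimers ending as the equatorial-formyl compound; the C8 centre made here is only transient.

Step 6
Reactants: 11 ent-3β-hydroxy-17-oxolabd-13Z-en-15-oic acid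
Product: 15 ent-3β,8β-dihydroxy-17-oxolabd-13Z-en-15-oic acid, via iodanyl aldehyde 12 (not isolated), via methoxy oxirane 13 (not isolated), via hydroxy dimethyl acetal 14 (not isolated)
Conditions: KOH (6 equiv), MeOH, 0 °C; PhI(OAc)2 (1.15 equiv), 0 °C → rt; then 1 M HCl, THF–H2O, rt
Reagents that add atoms: water, O
Why: Proposed new method: a Moriarty-type λ3-iodane α-hydroxylation, established for ketones, is applied to an α-branched aldehyde to make a tertiary α-hydroxy aldehyde with net inversion relative to electrophile approach: the enolate of 11 attacks PhI(OMe)2 at C8 from the face anti to the axial C10 methyl (the same preference as in step 4) to give 12, methoxide adds to the formyl group, and the resulting alkoxide displaces PhI by an internal 3-exo-tet SN2 with inversion, so the C8–O bond forms on the hindered C10-methyl face (13); methanolysis at the acetal carbon gives 14 and aqueous acid frees the aldehyde, so the C8 hydroxyl oxygen is the former formyl oxygen and the new formyl oxygen comes from water; the closest known reaction types are the Moriarty α-hydroxylation of ketones to α-hydroxy dimethyl acetals and the Stevens epoxy-ether solvolysis of α-halo aldehydes.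

**Compound list**

1 | 3-methylbut-2-enoic acid | CC(C)=CC(=O)O | starting material
2 | (2E,6E)-farnesyl bromide, (2E,6E)-1-bromo-3,7,11-trimethyldodeca-2,6,10-triene | CC(C)=CCC/C(C)=C/CC/C(C)=C/CBr | starting material
3 | dilithium 3-methylbuta-1,3-diene-1,1-diolate (dianion of 1) | [Li+].[Li+].C=C(C)C=C([O-])[O-] | intermediate
4 | lithium copper 3-methylbuta-1,3-diene-1,1-diolate (monovalent copper dienolate) | [Li+].[Cu+].C=C(C)C=C([O-])[O-] | intermediate
5 | (2Z,6E,10E)-3,7,11,15-tetramethylhexadeca-2,6,10,14-tetraenoic acid | CC(C)=CCC/C(C)=C/CC/C(C)=C/CC/C(C)=C\C(=O)O | intermediate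
6 | (2Z,6E,10E)-13-[(2R)-3,3-dimethyloxiran-2-yl]-3,7,11-trimethyltrideca-2,6,10-trienoic acid | CC1(C)O[C@@H]1CC/C(C)=C/CC/C(C)=C/CC/C(C)=C\C(=O)O | intermediate
7 | trimethylsilyl ester of 6 | CC1(C)O[C@@H]1CC/C(C)=C/CC/C(C)=C/CC/C(C)=C\C(=O)O[Si](C)(C)C | intermediate
8 | bis(trimethylsilyl) derivative of 9 (silyl ester and 3-O-silyl ether) | C/C(=C/C(=O)O[Si](C)(C)C)CC[C@H]1[C@]2(C)CC[C@@H](O[Si](C)(C)C)C(C)(C)[C@H]2CCC1=C | intermediate
9 | ent-3β-hydroxylabda-8(17),13Z-dien-15-oic acid, (2Z)-5-[(1R,4aS,6R,8aS)-6-hydroxy-5,5,8a-trimethyl-2-methylidenedecahydronaphthalen-1-yl]-3-methylpent-2-enoic acid; trans-decalin with 3-OH, C10 methyl and C9 side chain on one face | C/C(=C/C(=O)O)CC[C@H]1[C@]2(C)CC[C@@H](O)C(C)(C)[C@H]2CCC1=C | intermediate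
10 | ent-8α,17-epoxy-3β-hydroxylabd-13Z-en-15-oic acid; spiro-oxirane oxygen trans to the C10 methyl | C/C(=C/C(=O)O)CC[C@H]1[C@]2(C)CC[C@@H](O)C(C)(C)[C@H]2CC[C@@]1(O3)C3 | intermediate
11 | ent-3β-hydroxy-17-oxolabd-13Z-en-15-oic acid; formyl equatorial, C8–H cis to the C10 methyl | C/C(=C/C(=O)O)CC[C@H]1[C@]2(C)CC[C@@H](O)C(C)(C)[C@H]2CC[C@@H]1C=O | intermediate
12 | 8-[methoxy(phenyl)-λ3-iodanyl] derivative of 11; iodine trans to the C10 methyl, formyl axial | C/C(=C/C(=O)O)CC[C@H]1[C@]2(C)CC[C@@H](O)C(C)(C)[C@H]2CC[C@@]1(I(OC)c3ccccc3)C=O | intermediate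
13 | ent-8β,17-epoxy-3β-hydroxy-17-methoxylabd-13Z-en-15-oic acid; oxirane oxygen cis to the C10 methyl, C17 epimers | C/C(=C/C(=O)O)CC[C@H]1[C@]2(C)CC[C@@H](O)C(C)(C)[C@H]2CC[C@]1(O3)C3OC | intermediate
14 | ent-3β,8β-dihydroxy-17,17-dimethoxylabd-13Z-en-15-oic acid | C/C(=C/C(=O)O)CC[C@H]1[C@]2(C)CC[C@@H](O)C(C)(C)[C@H]2CC[C@]1(O)C(OC)OC | intermediate
15 | CNP0273710.1, ent-3β,8β-dihydroxy-17-oxolabd-13Z-en-15-oic acid, (2Z)-5-[(1S,2R,4aS,6R,8aR)-2-formyl-2,6-dihydroxy-5,5,8a-trimethyldecahydronaphthalen-1-yl]-3-methylpent-2-enoic acid; 3-OH, 8-OH, C10 methyl and side chain on one face, H-5, H-9 and CHO on the other | C/C(=C/C(=O)O)CC[C@H]1[C@]2(C)CC[C@@H](O)C(C)(C)[C@H]2CC[C@]1(O)C=O | target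

**Step count and risks**

Total steps: 6. Longest linear sequence: 6 (fully linear from 1 and 2).

Most likely to fail, first: step 6, the new reaction. The λ3-iodane may instead oxidise the methanol hemiacetal to the methyl ester or dehydrogenate to the enal, and attack at the fully substituted C8 may be slow or not fully face-selective. The fallback is known chemistry that forms the C8–C17 bond instead of the C8–O bond; it sets out from 9 and comes back at 15. Ozonise the exocyclic alkene of 9 selectively (O3, CH2Cl2–MeOH, pyridine, −78 °C, then Me2S) to the nor-ketone ent-3β-hydroxy-8-oxo-17-norlabd-13Z-en-15-oic acid F6. Add CH2=CHMgBr (5 equiv) with CeCl3 in THF at −78 → 0 °C, which attacks the ketone equatorially, anti to the axial C10 methyl, to give the vinyl carbinol ent-3β,8β-dihydroxy-8-vinyl-17-norlabd-13Z-en-15-oic acid F7 with the hydroxyl cis to the C10 methyl. A second ozonolysis (O3, CH2Cl2, −78 °C, then Me2S) cleaves the vinyl group to the formyl group of 15.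

Second: step 1. The γ/α ratio and, above all, the 2Z/2E ratio of the dienolate allylation may be too low for a clean acid. The fallback builds the Z alkene stereospecifically; it sets out from 2 and comes back at 5. Alkylate the dianion of methyl acetoacetate (NaH, then n-BuLi, THF, 0 °C) with 2 to the β-keto ester methyl (6E,10E)-7,11,15-trimethyl-3-oxohexadeca-6,10,14-trienoate F1. Treat it with Tf2O and aqueous Me4NOH (hexane, 0 °C) to form the enol triflate methyl (2E,6E,10E)-7,11,15-trimethyl-3-(trifluoromethylsulfonyloxy)hexadeca-2,6,10,14-tetraenoate F2. Couple with MeMgBr under Fe(acac)3 catalysis (THF–NMP, −30 °C, retention of geometry) to methyl (2Z,6E,10E)-3,7,11,15-tetramethylhexadeca-2,6,10,14-tetraenoate F3, and saponify (LiOH, THF–H2O, 50 °C) to 5.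

Third: step 3. The radical cascade is low-yielding at best, and here it runs on a carboxylic acid masked only as a labile silyl ester, which can bind titanium or manganese and stall the catalyst. The fallback returns to the substrate class for which this cascade is documented; it sets out from 6 and comes back at 9. Methylate 6 with Me3SiCHN2 (toluene–MeOH, 0 °C) to methyl (2Z,6E,10E)-13-[(2R)-3,3-dimethyloxiran-2-yl]-3,7,11-trimethyltrideca-2,6,10-trienoate F4. Cyclise it with stoichiometric Cp2TiCl (2.5 equiv, preformed from Cp2TiCl2 and Mn dust, THF, 0.01 M, rt) to methyl ent-3β-hydroxylabda-8(17),13Z-dien-15-oate F5, and saponify (LiOH, THF–H2O, 50 °C) to 9.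

**Further compounds**

F1 | step 1 | methyl (6E,10E)-7,11,15-trimethyl-3-oxohexadeca-6,10,14-trienoate | CC(C)=CCC/C(C)=C/CC/C(C)=C/CCC(=O)CC(=O)OC
F2 | step 1 | methyl (2E,6E,10E)-7,11,15-trimethyl-3-(trifluoromethylsulfonyloxy)hexadeca-2,6,10,14-tetraenoate | CC(C)=CCC/C(C)=C/CC/C(C)=C/CC/C(OS(=O)(=O)C(F)(F)F)=C\C(=O)OC
F3 | step 1 | methyl (2Z,6E,10E)-3,7,11,15-tetramethylhexadeca-2,6,10,14-tetraenoate | CC(C)=CCC/C(C)=C/CC/C(C)=C/CC/C(C)=C\C(=O)OC
F4 | step 3 | methyl (2Z,6E,10E)-13-[(2R)-3,3-dimethyloxiran-2-yl]-3,7,11-trimethyltrideca-2,6,10-trienoate | CC1(C)O[C@@H]1CC/C(C)=C/CC/C(C)=C/CC/C(C)=C\C(=O)OC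
F5 | step 3 | methyl ent-3β-hydroxylabda-8(17),13Z-dien-15-oate | C/C(=C/C(=O)OC)CC[C@H]1[C@]2(C)CC[C@@H](O)C(C)(C)[C@H]2CCC1=C
F6 | step 6 | ent-3β-hydroxy-8-oxo-17-norlabd-13Z-en-15-oic acid | C/C(=C/C(=O)O)CC[C@H]1[C@]2(C)CC[C@@H](O)C(C)(C)[C@H]2CCC1=O
F7 | step 6 | ent-3β,8β-dihydroxy-8-vinyl-17-norlabd-13Z-en-15-oic acid (vinyl trans, hydroxyl cis to the C10 methyl) | C/C(=C/C(=O)O)CC[C@H]1[C@]2(C)CC[C@@H](O)C(C)(C)[C@H]2CC[C@]1(O)C=C
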